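The hydroazulene is cut at C1–C5 and C9–C10 (C1 methyl-bearing fusion carbon, C2 acetoxy carbon, C4 carbinol, C5 fusion CH, C6 anisoate carbon, C8(Me)=C9). With C6 and C9 as ketones, the seven-membered ring (C5–C6–C7–C8–C9–C10–C1) is a 1,4-dione that arises by inserting the C1=C10 alkene between C5 and C9 of a cyclopentane-1,3-dione. One operation, enone–alkene [2+2] photocycloaddition then retro-aldol opening of the cyclobutane, closes the cyclopentane, expands the dione ring to the cycloheptane and sets quaternary C1. The precursor is a monocyclic 3-benzyloxy-4-methylcyclopent-2-enone bearing on C5 the C4 carbinol (free OH, isopropyl) and a tether ending in the C2 acetate and the isopropenyl group.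

Key step: step 9

Remarks on the design
- The target was read as C1 R, C2 S, C4 R, C5 S, C6 S with a trans ring fusion. The C2/C4/C5/C1 geometries of the precursor (16) and of the dione (19) agree with it, so no structure needed correction.
- The enol oxygen on C9 lies next to the methyl-bearing C8 and is the more hindered of the two dione oxygens, so a late O-acylation cannot be trusted to select it. It is therefore fixed as a benzyl ether on the simple dione (step 2), where the regioisomers can be separated.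
- The C4 hydroxyl stays free and the C2 oxygen already carries the final acetate. The benzyl ether is removed by neutral hydrogenolysis, which spares the acetate and avoids alkoxide-driven retro-aldol of the C4 ketol.
- C6 is reduced before C9 is touched, because only C6 has a β-hydroxyl for directed hydride delivery.
- Assumption: C8 and the ring carbinol carbon of 8–15 are carried as epimeric mixtures, since both become sp2 later; the acid-labile 3-alkoxy-allylic alcohols 8, 9 and 13–15 are handled on base-washed silica.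

Step 1
Reactants: 1 3-methylbutan-2-one; 2 methacrolein
Product: 4 (5S)-5-hydroxy-2,6-dimethylhept-6-en-3-one, via enol borinate 3 (not isolated)
Conditions: (+)-Ipc2BCl, Et3N, Et2O, −78 → 0 °C; 2, −78 → −20 °C; H2O2, MeOH, pH 7 buffer
Reagents that add atoms: none
Why: Boron-mediated methyl ketone aldol (Paterson aldol): enolisation occurs on the methyl side and the chiral enol borinate should attack the Si face of methacrolein, giving the (S)-carbinol that becomes C2.

Step 2
Reactants: 5 4-methylcyclopentane-1,3-dione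
Product: 6 3-(benzyloxy)-4-methylcyclopent-2-en-1-one
Conditions: BnOH, p-TsOH (cat.), PhH, reflux (Dean–Stark); chromatography removes the 5-methyl regioisomer, which is re-equilibrated under the same conditions
Reagents that add atoms: benzyl alcohol, OCc1ccccc1
Why: Acid-catalysed vinylogous ester formation from the enolised 1,3-dione places the benzyl group on the future C9 oxygen at a stage where the two regioisomeric ethers are separable and interconvertible.

Step 3
Reactants: 6 3-(benzyloxy)-4-methylcyclopent-2-en-1-one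
Product: 7 3-(benzyloxy)-2-bromo-4-methylcyclopent-2-en-1-one
Conditions: NBS, CH2Cl2, 0 °C
Reagents that add atoms: N-bromosuccinimide, O=C1CCC(=O)N1Br
Why: Electrophilic α-bromination of the electron-rich vinylogous ester at its nucleophilic C2, the future C5.

Step 4
Reactants: 7 3-(benzyloxy)-2-bromo-4-methylcyclopent-2-en-1-one
Product: 8 3-(benzyloxy)-2-bromo-4-methylcyclopent-2-en-1-ol
Conditions: i-Bu2AlH, CH2Cl2, −78 °C; aq. KNa tartrate
Reagents that add atoms: none
Why: 1,2-Reduction of the vinylogous ester carbonyl by the aluminium hydride masks the future C6 ketone as a carbinol, so that the ring can later be metalated without an electrophilic carbonyl or acidic α-protons.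

Step 5
Reactants: 8 3-(benzyloxy)-2-bromo-4-methylcyclopent-2-en-1-ol
Product: 9 [3-(benzyloxy)-2-bromo-4-methylcyclopent-2-en-1-yl]oxy(tert-butyl)dimethylsilane
Conditions: TBSCl, imidazole, DMF, rt
Reagents that add atoms: tert-butyldimethylsilyl chloride, CC(C)(C)[Si](C)(C)Cl
Why: Standard silylation of a secondary alcohol removes the acidic proton and stabilises the acid-sensitive 3-alkoxy-allylic alcohol.

Step 6
Reactants: 9 [3-(benzyloxy)-2-bromo-4-methylcyclopent-2-en-1-yl]oxy(tert-butyl)dimethylsilane; 4 (5S)-5-hydroxy-2,6-dimethylhept-6-en-3-one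
Product: 13 (3S,5R)-5-[2-(benzyloxy)-5-(tert-butyldimethylsilyloxy)-3-methylcyclopent-1-en-1-yl]-2,6-dimethylhept-1-ene-3,5-diol, via vinyllithium 10 (not isolated), via alkenylcerium dichloride 11 (not isolated), via lithium alkoxide 12 (not isolated)
Conditions: 9, t-BuLi (2 equiv), Et2O, −78 °C; CeCl3, THF, −78 °C; 4 pre-treated with MeLi (1 equiv), THF, −78 °C; −78 → −40 °C; aq. NaHCO3
Reagents that add atoms: none
Why: Bromine–lithium exchange, transmetalation to the weakly basic alkenylcerium reagent and 1,2-addition to the hindered, enolisable ketone form C4–C5; the metal-bridged β-alkoxide chelate exposes the ketone face anti to the isopropenyl group, which should give the 1,3-syn diol (C4 R) by chelation-controlled 1,3-induction.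

Step 7
Reactants: 13 (3S,5R)-5-[2-(benzyloxy)-5-(tert-butyldimethylsilyloxy)-3-methylcyclopent-1-en-1-yl]-2,6-dimethylhept-1-ene-3,5-diol
Product: 14 (3S,5R)-5-[2-(benzyloxy)-5-(tert-butyldimethylsilyloxy)-3-methylcyclopent-1-en-1-yl]-5-hydroxy-2,6-dimethylhept-1-en-3-yl acetate
Conditions: Ac2O, pyridine, DMAP (cat.), CH2Cl2, 0 °C
Reagents that add atoms: acetic anhydride, CC(=O)OC(C)=O
Why: DMAP-catalysed acylation distinguishes the secondary allylic C2 hydroxyl from the hindered tertiary C4 hydroxyl and installs the acetate of the target.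

Step 8
Reactants: 14 (3S,5R)-5-[2-(benzyloxy)-5-(tert-butyldimethylsilyloxy)-3-methylcyclopent-1-en-1-yl]-5-hydroxy-2,6-dimethylhept-1-en-3-yl acetate
Product: 16 (3S,5R)-5-[2-(benzyloxy)-3-methyl-5-oxocyclopent-1-en-1-yl]-5-hydroxy-2,6-dimethylhept-1-en-3-yl acetate, via allylic alcohol 15 (not isolated)
Conditions: Bu4NF, THF, 0 °C; then MnO2, CH2Cl2, rt
Reagents that add atoms: none
Why: Fluoride desilylation followed by MnO2 oxidation of the activated 3-alkoxy-allylic alcohol regenerates the vinylogous ester with the ketone at C6 and the benzyl enol ether at C9, while the acetate shields the other allylic alcohol from oxidation.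

Step 9
Reactants: 16 (3S,5R)-5-[2-(benzyloxy)-3-methyl-5-oxocyclopent-1-en-1-yl]-5-hydroxy-2,6-dimethylhept-1-en-3-yl acetate
Product: 19 (1S,3R,3aR,8aR)-3-hydroxy-6,8a-dimethyl-4,7-dioxo-3-(propan-2-yl)decahydroazulen-1-yl acetate, via cyclobutane photoadduct 17 (not isolated), via cyclobutanol 18 (not isolated)
Conditions: hν (Pyrex-filtered medium-pressure Hg lamp), degassed CH2Cl2, 0 °C; then H2 (1 atm), Pd(OH)2/C, EtOAc, rt; then DBU (0.2 equiv), PhMe, rt
Reagents that add atoms: none
Why: Excitation of the 3-alkoxy-enone (C6=O, C5=C9) gives a triplet that bonds C5 to C1 and then collapses the 1,4-diradical through C9–C10 to the cis-fused cyclobutane 17, the straight adduct of an intramolecular de Mayo reaction; hydrogenolysis frees the C9 cyclobutanol 18, whose strain-driven retro-aldol cleaves C5–C9. The cyclopentane closes by 1,5-bonding (5-exo, rule of five), and the cycloheptane forms by two-carbon expansion of the ring C5–C6–C7–C8–C9 in the fragmentation. C1 is set by the alkene face that adds: the C4–OH···O=C6 hydrogen bond holds the C4 oxygen syn to C6 and puts the tether on the enone face anti to isopropyl, and A(1,2) strain keeps C2–H rather than the acetoxy group beside the C1 methyl, so C10 ends cis to the C2 oxygen and the methyl cis to the C4 oxygen. C5 is set after the fragmentation by amidine-mediated equilibration, which should favour the trans-fused epimer because it keeps the C4–OH···O=C6 hydrogen bond and avoids a cis isopropyl/C6 contact. The step needs the C9 rather than the C6 enol ether (fixed in step 2), straight rather than crossed addition (three-atom tether) and the correct C1 face (the two conformational elements above); C8 stays epimeric until step 12.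

Step 10
Reactants: 19 (1S,3R,3aR,8aR)-3-hydroxy-6,8a-dimethyl-4,7-dioxo-3-(propan-2-yl)decahydroazulen-1-yl acetate
Product: 20 (1S,3R,3aS,4S,8aR)-3,4-dihydroxy-6,8a-dimethyl-7-oxo-3-(propan-2-yl)decahydroazulen-1-yl acetate
Conditions: Me4NBH(OAc)3, MeCN–AcOH (1:1), −30 → −20 °C
Reagents that add atoms: none
Why: Hydroxyl-directed reduction (Evans–Saksena): the C4 hydroxyl binds the acetoxyborohydride and delivers hydride to the C6 face syn to the C4 oxygen, giving the 1,3-anti diol (C6 S), while the C9 ketone, lacking a β-hydroxyl, is not reduced.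

Step 11
Reactants: 20 (1S,3R,3aS,4S,8aR)-3,4-dihydroxy-6,8a-dimethyl-7-oxo-3-(propan-2-yl)decahydroazulen-1-yl acetate
Product: 22 (1S,3R,3aS,4S,8aR)-1-(acetyloxy)-6,8a-dimethyl-7-oxo-3-(propan-2-yl)-3-(triethylsilyloxy)decahydroazulen-4-yl 4-methoxybenzoate, via C6 anisoate 21 (not isolated)
Conditions: 4-MeOC6H4COCl, DMAP, pyridine, CH2Cl2, rt; then TESOTf, 2,6-lutidine, 0 °C
Reagents that add atoms: 4-methoxybenzoyl chloride, COc1ccc(C(Cl)=O)cc1; triethylsilyl triflate, CC[Si](CC)(CC)OS(=O)(=O)C(F)(F)F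
Why: Nucleophilic acyl-transfer catalysis esterifies only the secondary C6 alcohol, and the silyl triflate then caps the hindered tertiary C4 alcohol so that it survives triflic anhydride in the next step.

Step 12
Reactants: 22 (1S,3R,3aS,4S,8aR)-1-(acetyloxy)-6,8a-dimethyl-7-oxo-3-(propan-2-yl)-3-(triethylsilyloxy)decahydroazulen-4-yl 4-methoxybenzoate
Product: 23 (1S,3R,3aS,4S,8aR)-1-(acetyloxy)-6,8a-dimethyl-3-(propan-2-yl)-3-(triethylsilyloxy)-7-(trifluoromethylsulfonyloxy)-1,2,3,3a,4,5,8,8a-octahydroazulen-4-yl 4-methoxybenzoate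
Conditions: Tf2O, 2,6-di-tert-butyl-4-methylpyridine, CH2Cl2, 0 °C → rt
Reagents that add atoms: triflic anhydride, O=S(=O)(OS(=O)(=O)C(F)(F)F)C(F)(F)F
Why: Enol triflate formation by O-triflation of the ketone and proton loss under equilibrating, base-poor conditions should favour the more substituted C8=C9 isomer, tolerates the esters and erases the C8 stereocentre.

Step 13
Reactants: 23 (1S,3R,3aS,4S,8aR)-1-(acetyloxy)-6,8a-dimethyl-3-(propan-2-yl)-3-(triethylsilyloxy)-7-(trifluoromethylsulfonyloxy)-1,2,3,3a,4,5,8,8a-octahydroazulen-4-yl 4-methoxybenzoate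
Product: 24 (1S,3R,3aS,4S,8aR)-1-(acetyloxy)-6,8a-dimethyl-3-(propan-2-yl)-3-(triethylsilyloxy)-1,2,3,3a,4,5,8,8a-octahydroazulen-4-yl 4-methoxybenzoate
Conditions: Pd(OAc)2 (cat.), PPh3, Bu3N, HCO2H, DMF, 60 °C
Reagents that add atoms: none
Why: Palladium-catalysed formate reduction of an enol triflate (oxidative addition to zerovalent palladium, formate exchange, decarboxylation, reductive elimination) replaces OTf by H and leaves the esters untouched.

Step 14
Reactants: 24 (1S,3R,3aS,4S,8aR)-1-(acetyloxy)-6,8a-dimethyl-3-(propan-2-yl)-3-(triethylsilyloxy)-1,2,3,3a,4,5,8,8a-octahydroazulen-4-yl 4-methoxybenzoate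
Product: 25 (1S,3R,3aS,4S,8aR)-1-(acetyloxy)-3-hydroxy-6,8a-dimethyl-3-(propan-2-yl)-1,2,3,3a,4,5,8,8a-octahydroazulen-4-yl 4-methoxybenzoate
Conditions: HF·pyridine, THF–pyridine, 0 °C → rt
Reagents that add atoms: none
Why: Fluoride cleavage of the tertiary triethylsilyl ether under buffered conditions leaves both esters and the trisubstituted alkene intact and gives the target.

Compound list
1 | 3-methylbutan-2-one | CC(C)C(C)=O | starting material
2 | methacrolein | C=C(C)C=O | starting material
3 | 3-methylbut-1-en-2-yl diisopinocampheylborinate (enol borinate of 1) | C=C(OB([C@H]1C[C@H]2C[C@@H]([C@@H]1C)C2(C)C)[C@H]1C[C@H]2C[C@@H]([C@@H]1C)C2(C)C)C(C)C | intermediate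
4 | (5S)-5-hydroxy-2,6-dimethylhept-6-en-3-one | C=C(C)[C@@H](O)CC(=O)C(C)C | intermediate
5 | 4-methylcyclopentane-1,3-dione | CC1CC(=O)CC1=O | starting material
6 | 3-(benzyloxy)-4-methylcyclopent-2-en-1-one (racemic) | CC1CC(=O)C=C1OCc1ccccc1 | intermediate
7 | 3-(benzyloxy)-2-bromo-4-methylcyclopent-2-en-1-one (racemic) | CC1CC(=O)C(Br)=C1OCc1ccccc1 | intermediate
8 | 3-(benzyloxy)-2-bromo-4-methylcyclopent-2-en-1-ol (racemic, both relative configurations) | CC1CC(O)C(Br)=C1OCc1ccccc1 | intermediate
9 | [3-(benzyloxy)-2-bromo-4-methylcyclopent-2-en-1-yl]oxy(tert-butyl)dimethylsilane | CC1CC(O[Si](C)(C)C(C)(C)C)C(Br)=C1OCc1ccccc1 | intermediate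
10 | [2-(benzyloxy)-5-(tert-butyldimethylsilyloxy)-3-methylcyclopent-1-en-1-yl]lithium | CC1CC(O[Si](C)(C)C(C)(C)C)C([Li])=C1OCc1ccccc1 | intermediate
11 | dichloro[2-(benzyloxy)-5-(tert-butyldimethylsilyloxy)-3-methylcyclopent-1-en-1-yl]cerium | CC1CC(O[Si](C)(C)C(C)(C)C)C([Ce](Cl)Cl)=C1OCc1ccccc1 | intermediate
12 | lithium (3S)-2,6-dimethyl-5-oxohept-1-en-3-olate | C=C(C)[C@@H](O[Li])CC(=O)C(C)C | intermediate
13 | (3S,5R)-5-[2-(benzyloxy)-5-(tert-butyldimethylsilyloxy)-3-methylcyclopent-1-en-1-yl]-2,6-dimethylhept-1-ene-3,5-diol (ring carbons epimeric) | C=C(C)[C@@H](O)C[C@@](O)(C(C)C)C1=C(OCc2ccccc2)C(C)CC1O[Si](C)(C)C(C)(C)C | intermediate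
14 | (3S,5R)-5-[2-(benzyloxy)-5-(tert-butyldimethylsilyloxy)-3-methylcyclopent-1-en-1-yl]-5-hydroxy-2,6-dimethylhept-1-en-3-yl acetate | C=C(C)[C@@H](OC(C)=O)C[C@@](O)(C(C)C)C1=C(OCc2ccccc2)C(C)CC1O[Si](C)(C)C(C)(C)C | intermediate
15 | (3S,5R)-5-[2-(benzyloxy)-5-hydroxy-3-methylcyclopent-1-en-1-yl]-5-hydroxy-2,6-dimethylhept-1-en-3-yl acetate | C=C(C)[C@@H](OC(C)=O)C[C@@](O)(C(C)C)C1=C(OCc2ccccc2)C(C)CC1O | intermediate
16 | (3S,5R)-5-[2-(benzyloxy)-3-methyl-5-oxocyclopent-1-en-1-yl]-5-hydroxy-2,6-dimethylhept-1-en-3-yl acetate (key-step precursor, C8 epimers) | C=C(C)[C@@H](OC(C)=O)C[C@@](O)(C(C)C)C1=C(OCc2ccccc2)C(C)CC1=O | intermediate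
17 | cyclobutane photoadduct: C1–C5 and C9–C10 formed, cis-fused, benzyl ether on C9, ketone at C6 | O=C1CC(C)[C@]2(OCc4ccccc4)C[C@@]3(C)[C@@H](OC(C)=O)C[C@@](O)(C(C)C)[C@@]123 | intermediate
18 | C9 cyclobutanol of the photoadduct | O=C1CC(C)[C@]2(O)C[C@@]3(C)[C@@H](OC(C)=O)C[C@@](O)(C(C)C)[C@@]123 | intermediate
19 | (1S,3R,3aR,8aR)-3-hydroxy-6,8a-dimethyl-4,7-dioxo-3-(propan-2-yl)decahydroazulen-1-yl acetate (trans-fused 6,9-dione, C8 epimers) | O=C1CC(C)C(=O)C[C@@]2(C)[C@@H](OC(C)=O)C[C@@](O)(C(C)C)[C@H]12 | intermediate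
20 | (1S,3R,3aS,4S,8aR)-3,4-dihydroxy-6,8a-dimethyl-7-oxo-3-(propan-2-yl)decahydroazulen-1-yl acetate | O[C@H]1CC(C)C(=O)C[C@@]2(C)[C@@H](OC(C)=O)C[C@@](O)(C(C)C)[C@H]12 | intermediate
21 | (1S,3R,3aS,4S,8aR)-1-(acetyloxy)-3-hydroxy-6,8a-dimethyl-7-oxo-3-(propan-2-yl)decahydroazulen-4-yl 4-methoxybenzoate | COc1ccc(C(=O)O[C@H]2CC(C)C(=O)C[C@@]3(C)[C@@H](OC(C)=O)C[C@@](O)(C(C)C)[C@H]23)cc1 | intermediate
22 | (1S,3R,3aS,4S,8aR)-1-(acetyloxy)-6,8a-dimethyl-7-oxo-3-(propan-2-yl)-3-(triethylsilyloxy)decahydroazulen-4-yl 4-methoxybenzoate | COc1ccc(C(=O)O[C@H]2CC(C)C(=O)C[C@@]3(C)[C@@H](OC(C)=O)C[C@@](O[Si](CC)(CC)CC)(C(C)C)[C@H]23)cc1 | intermediate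
23 | C8=C9 enol triflate of 22 | COc1ccc(C(=O)O[C@H]2CC(C)=C(OS(=O)(=O)C(F)(F)F)C[C@@]3(C)[C@@H](OC(C)=O)C[C@@](O[Si](CC)(CC)CC)(C(C)C)[C@H]23)cc1 | intermediate
24 | C4 triethylsilyl ether of the target | COc1ccc(C(=O)O[C@H]2CC(C)=CC[C@@]3(C)[C@@H](OC(C)=O)C[C@@](O[Si](CC)(CC)CC)(C(C)C)[C@H]23)cc1 | intermediate
25 | (1S,3R,3aS,4S,8aR)-1-(acetyloxy)-3-hydroxy-6,8a-dimethyl-3-(propan-2-yl)-1,2,3,3a,4,5,8,8a-octahydroazulen-4-yl 4-methoxybenzoate | COc1ccc(C(=O)O[C@H]2CC(C)=CC[C@@]3(C)[C@@H](OC(C)=O)C[C@@](O)(C(C)C)[C@H]23)cc1 | target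

Total step count: 14. Longest linear sequence: 13 steps (5 → 25 through steps 2–14); the aldol branch (step 1) joins at step 6.

Steps most likely to fail

Step 9. The facial selectivity at C1 may erode if the hydrogen bond is not maintained, for instance in the C8 epimer whose methyl shields the reacting face. C5 may also fail to reach the trans-fused epimer under a base mild enough to spare the free C4 ketol. The fallback sets out from 16 and returns at 19. The tertiary hydroxyl of 16 is silylated (TESOTf, 2,6-lutidine) to the triethylsilyl ether F1, so that face control rests on A(1,2) strain and the bulk of the silyl ether. Irradiation gives the silylated photoadduct F2, hydrogenolysis the silylated cyclobutanol F3, and retro-aldol the silylated dione F4. Without a free ketol, F4 can be equilibrated at C5 with DBU in hot PhMe free of retro-aldol risk, and HF·pyridine then gives 19.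

Step 6. The cerium reagent may enolise the isopropyl ketone, the aldolate may revert, or the 1,3-induction may be weak. The fallback sets out from 10 (with 2) and returns at 14; it reverses the order of bond formation. Vinyllithium 10 is acylated with N-methoxy-N-methylacetamide to the methyl ketone F5. Its boron enolate, made with (−)-Ipc2BCl and Et3N, adds to methacrolein 2 to give the (R)-aldol F6. Chelation-controlled addition of the smaller isopropyl nucleophile (i-PrMgCl, CeCl3) to the alkoxide of F6 should give the (3R,5R)-diol F7, which has the correct C4 configuration. Mitsunobu esterification with acetic acid (PPh3, DIAD) then inverts C2 and delivers 14.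

Step 12. Proton loss toward C10 instead of C8 would give the regioisomeric triflate, and the silyl ether may be attacked by the anhydride. The fallback sets out from 22 and returns at 23; regiochemistry is settled by equilibrating an isolated silyl enol ether. Me3SiI with (Me3Si)2NH in CH2Cl2 gives the thermodynamic trimethylsilyl enol ether F8 (C8=C9), and CsF with PhNTf2 in DME converts it into 23 with the double bond position unchanged.

Further compounds
F1 | step 9 | C4 triethylsilyl ether of 16 | C=C(C)[C@@H](OC(C)=O)C[C@@](O[Si](CC)(CC)CC)(C(C)C)C1=C(OCc2ccccc2)C(C)CC1=O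
F2 | step 9 | silylated cyclobutane photoadduct | O=C1CC(C)[C@]2(OCc4ccccc4)C[C@@]3(C)[C@@H](OC(C)=O)C[C@@](O[Si](CC)(CC)CC)(C(C)C)[C@@]123
F3 | step 9 | silylated cyclobutanol | O=C1CC(C)[C@]2(O)C[C@@]3(C)[C@@H](OC(C)=O)C[C@@](O[Si](CC)(CC)CC)(C(C)C)[C@@]123
F4 | step 9 | C4 triethylsilyl ether of dione 19 | O=C1CC(C)C(=O)C[C@@]2(C)[C@@H](OC(C)=O)C[C@@](O[Si](CC)(CC)CC)(C(C)C)[C@H]12
F5 | step 6 | 1-[2-(benzyloxy)-5-(tert-butyldimethylsilyloxy)-3-methylcyclopent-1-en-1-yl]ethan-1-one | CC(=O)C1=C(OCc2ccccc2)C(C)CC1O[Si](C)(C)C(C)(C)C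
F6 | step 6 | (3R)-1-[2-(benzyloxy)-5-(tert-butyldimethylsilyloxy)-3-methylcyclopent-1-en-1-yl]-3-hydroxy-4-methylpent-4-en-1-one | C=C(C)[C@H](O)CC(=O)C1=C(OCc2ccccc2)C(C)CC1O[Si](C)(C)C(C)(C)C
F7 | step 6 | (3R,5R)-5-[2-(benzyloxy)-5-(tert-butyldimethylsilyloxy)-3-methylcyclopent-1-en-1-yl]-2,6-dimethylhept-1-ene-3,5-diol | C=C(C)[C@H](O)C[C@@](O)(C(C)C)C1=C(OCc2ccccc2)C(C)CC1O[Si](C)(C)C(C)(C)C
F8 | step 12 | C8=C9 trimethylsilyl enol ether of 22 | COc1ccc(C(=O)O[C@H]2CC(C)=C(O[Si](C)(C)C)C[C@@]3(C)[C@@H](OC(C)=O)C[C@@](O[Si](CC)(CC)CC)(C(C)C)[C@H]23)cc1
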